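**Retrosynthetic overview**
- The C13 acetate comes from Mitsunobu inversion of an erythro 11,12-epoxy-13-ol; the oxirane (last ring formed) comes from matched Sharpless epoxidation of the macrocyclic 13R allylic alcohol.
- The 14-membered carbocycle and the trans-fused α-methylene-γ-butyrolactone are closed together across C1–C2 by a new chiral-acid-catalysed macrocyclising allylboration–lactonisation of a seco enal carrying a geometrically defined 2-(methoxycarbonyl)allyl boronate.
- That boronate comes from a 2-ynoate by 1,4-hydroalumination and C-alkylation with ICH2Bpin; the ynoate comes from a homopropargylic alcohol.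
- The C13–C14 bond and the C13 stereocentre come from phosphoric-acid-catalysed propargylation of a C13 enal; C2–C13 with all three E-trisubstituted olefins comes from (2E,6E)-farnesol by SeO2 oxidation of the terminal (E)-methyl.
- Ring order: carbocycle plus lactone in one step, then the epoxide.

Assumption: cembrane numbering is used for the macrocycles (C1 = lactone β-CH, C2 = lactone O–CH, C13 = CH–OAc, C14 = CH2, C15/C16/C17 = lactone α-carbon, carbonyl and exocyclic CH2); the target is then (1R,2S,3E,7E,11R,12S,13S).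

**Step 1**
Reactants: 1 (2E,6E)-farnesol
Product: 2 (2E,6E)-farnesyl tert-butyldimethylsilyl ether
Conditions: TBSCl, imidazole, CH2Cl2, 0 °C → rt
Reagents that add atoms: tert-butyldimethylsilyl chloride, CC(C)(C)[Si](C)(C)Cl
Why: Standard silyl ether formation on the primary allylic alcohol; no stereocentre is involved and both E olefins are untouched.

**Step 2**
Reactants: 2 farnesyl TBS ether
Product: 3 (2E,6E,10E)-12-[(tert-butyldimethylsilyl)oxy]-2,6,10-trimethyldodeca-2,6,10-trien-1-ol
Conditions: SeO2 (0.1 equiv), t-BuOOH (3 equiv), salicylic acid (0.1 equiv), CH2Cl2, 0 °C → rt (any over-oxidised enal is pooled into step 3)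
Reagents that add atoms: tert-butyl hydroperoxide, CC(C)(C)OO
Why: SeO2-catalysed allylic oxidation (ene reaction then 2,3-sigmatropic shift) hydroxylates the (E)-methyl of the electron-rich terminal isopropylidene selectively, which fixes the future 11E geometry, while the allylic-ether olefin is deactivated.

**Step 3**
Reactants: 3 terminal allylic alcohol
Product: 4 (2E,6E,10E)-12-[(tert-butyldimethylsilyl)oxy]-2,6,10-trimethyldodeca-2,6,10-trienal
Conditions: MnO2 (15 equiv), CH2Cl2, rt
Reagents that add atoms: none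
Why: MnO2 allylic oxidation gives the enal without E/Z isomerisation or over-oxidation.

**Step 4**
Reactants: 4 silyloxy trienal; 5 allenylboronic acid pinacol ester
Product: 7 (4R,5E,9E,13E)-15-[(tert-butyldimethylsilyl)oxy]-5,9,13-trimethylpentadeca-5,9,13-trien-1-yn-4-ol, via borate ester 6 (not isolated)
Conditions: (R)-TRIP phosphoric acid (10 mol%), 4 Å MS, toluene, −20 °C; aq. NaHCO3
Reagents that add atoms: none
Why: Chiral phosphoric acid-catalysed propargylation of the aldehyde by the allenyl boronate (SE2' through a closed six-membered transition state) forms C13–C14; the (R)-catalyst is expected to direct Re-face attack as in the parent allylboration, giving the 4R carbinol (= C13 R), to be confirmed by Mosher ester analysis.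

**Step 5**
Reactants: 7 homopropargylic alcohol
Product: 8 (4R,5E,9E,13E)-4,15-bis[(tert-butyldimethylsilyl)oxy]-5,9,13-trimethylpentadeca-5,9,13-trien-1-yne
Conditions: TBSOTf, 2,6-lutidine, CH2Cl2, −78 → 0 °C
Reagents that add atoms: tert-butyldimethylsilyl triflate, CC(C)(C)[Si](C)(C)OS(=O)(=O)C(F)(F)F
Why: Silyl triflate silylation of the hindered secondary alcohol proceeds with retention and leaves the alkyne and olefins untouched.

**Step 6**
Reactants: 8 bis-silyl enyne
Product: 10 methyl (5R,6E,10E,14E)-5,16-bis[(tert-butyldimethylsilyl)oxy]-6,10,14-trimethylhexadeca-6,10,14-trien-2-ynoate, via lithium acetylide 9 (not isolated)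
Conditions: n-BuLi, THF, −78 °C; then ClCO2Me, −78 → 0 °C
Reagents that add atoms: methyl chloroformate, COC(=O)Cl
Why: Deprotonation of the terminal alkyne and C-acylation of the acetylide installs C16 as the ester; silyl ethers and the C13 centre are inert.

**Step 7**
Reactants: 10 ynoate; 11 2-(iodomethyl)-4,4,5,5-tetramethyl-1,3,2-dioxaborolane
Product: 13 methyl (2Z,5R,6E,10E,14E)-5,16-bis[(tert-butyldimethylsilyl)oxy]-6,10,14-trimethyl-2-[(4,4,5,5-tetramethyl-1,3,2-dioxaborolan-2-yl)methyl]hexadeca-2,6,10,14-tetraenoate, via alkenylalane 12 (not isolated)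
Conditions: i-Bu2AlH, HMPA, THF, 0 °C; then 11, 0 °C → rt
Reagents that add atoms: none
Why: HMPA-complexed i-Bu2AlH adds hydride 1,4 to the ynoate by cis H–Al delivery without touching the ester, and C-alkylation of the α-aluminio enoate by the α-iodo boronate with retention places C14 trans to CH2B (cis to CO2Me), the geometry required for an anti allylboration.

**Step 8**
Reactants: 13 bis-silyl allylboronate
Product: 14 methyl (2Z,5R,6E,10E,14E)-5-[(tert-butyldimethylsilyl)oxy]-16-hydroxy-6,10,14-trimethyl-2-[(4,4,5,5-tetramethyl-1,3,2-dioxaborolan-2-yl)methyl]hexadeca-2,6,10,14-tetraenoate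
Conditions: PPTS (0.2 equiv), MeOH, 0 °C → rt
Reagents that add atoms: none
Why: Mild acid-catalysed methanolysis cleaves the unhindered primary allylic silyl ether much faster than the hindered secondary one, and the pinacol boronate and ester tolerate it.

**Step 9**
Reactants: 14 allylic alcohol
Product: 15 methyl (2Z,5R,6E,10E,14E)-5-[(tert-butyldimethylsilyl)oxy]-6,10,14-trimethyl-16-oxo-2-[(4,4,5,5-tetramethyl-1,3,2-dioxaborolan-2-yl)methyl]hexadeca-2,6,10,14-tetraenoate
Conditions: MnO2 (20 equiv), CH2Cl2, rt; filter, use at once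
Reagents that add atoms: none
Why: Neutral MnO2 allylic oxidation gives the (E)-enal and spares the allyl boronate, whose uncatalysed addition to an enal is slow at rt because of the electron-withdrawing ester.

**Step 10**
Reactants: 15 seco enal allylboronate
Product: 17 (1R,2S,3E,7E,11E,13R)-13-[(tert-butyldimethylsilyl)oxy]cembra-3,7,11,15(17)-tetraen-16,2-olide, via macrocyclic borate ester 16 (not isolated)
Conditions: (R)-TRIP N-triflylphosphoramide (10 mol%), 4 Å MS, toluene, 1 mM (15 added over 12 h), −20 °C → rt; then 40 °C, 2 h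
Reagents that add atoms: none
Why: Proposed new method: a chiral Brønsted acid-catalysed macrocyclising allylboration–lactonisation in which the N-triflylphosphoramide hydrogen-bonds to a boronate oxygen and the formyl C–H of 15 and so accelerates the otherwise sluggish closed six-membered chair addition of the electron-poor 2-(methoxycarbonyl)allyl boronate, so that at 1 mM the 14-membered ring closes faster than oligomerisation or the uncatalysed background; with C3 and C14 (trans to CH2B) both equatorial the adduct is anti, the (R)-catalyst pocket exposes the Re face of the enal (2S, hence 1R), and the O–B alkoxide then acylates on the methyl ester to give the trans-fused α-methylene-γ-butyrolactone; the closest known reaction types are chiral phosphoric acid-catalysed intermolecular allyl- and crotylboration of aldehydes with pinacol boronates, acid-catalysed additions of 2-alkoxycarbonyl allylboronates that give α-methylene-γ-butyrolactones, and uncatalysed macrocyclising allylboration used for ten-membered germacranolide rings.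

**Step 11**
Reactants: 17 silyl-protected macrolactone
Product: 18 (1R,2S,3E,7E,11E,13R)-13-hydroxycembra-3,7,11,15(17)-tetraen-16,2-olide
Conditions: HF·pyridine, pyridine, THF, 0 °C → rt
Reagents that add atoms: none
Why: Buffered fluoride desilylation frees the C13 alcohol without base, so the α-methylene lactone is not attacked.

**Step 12**
Reactants: 18 macrocyclic allylic alcohol
Product: 19 (1R,2S,3E,7E,11R,12R,13R)-11,12-epoxy-13-hydroxycembra-3,7,15(17)-trien-16,2-olide
Conditions: Ti(OiPr)4 (0.2 equiv), D-(−)-DIPT (0.3 equiv), t-BuOOH (2 equiv, in decane), 4 Å MS, CH2Cl2, −20 °C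
Reagents that add atoms: tert-butyl hydroperoxide, CC(C)(C)OO
Why: Katsuki–Sharpless asymmetric epoxidation epoxidises only the olefin of the allylic alcohol; D-(−)-tartrate with the 13R carbinol is the matched (fast, erythro) pairing and sets C11 and C12 with the oxirane geometry of the target (the 12-descriptor reads R here only because the free OH changes the CIP ranking).

**Step 13**
Reactants: 19 erythro epoxy alcohol
Product: 20 (1R,2S,3E,7E,11R,12S,13S)-13-acetoxy-11,12-epoxycembra-3,7,15(17)-trien-16,2-olide (target)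
Conditions: PPh3, DIAD, AcOH, toluene, 0 °C → rt
Reagents that add atoms: acetic acid, CC(=O)O
Why: Mitsunobu reaction: SN2 displacement of the alkoxyphosphonium by acetate inverts C13 to S and installs the acetate in one operation, giving the threo epoxy acetate that direct epoxidation of a 13S alcohol would not deliver.

**Compound list**
1 | (2E,6E)-farnesol | OC/C=C(\C)CC/C=C(\C)CCC=C(C)C | starting material
2 | (2E,6E)-farnesyl tert-butyldimethylsilyl ether | CC(C)(C)[Si](C)(C)OC/C=C(\C)CC/C=C(\C)CCC=C(C)C | intermediate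
3 | (2E,6E,10E)-12-[(tert-butyldimethylsilyl)oxy]-2,6,10-trimethyldodeca-2,6,10-trien-1-ol | CC(C)(C)[Si](C)(C)OC/C=C(\C)CC/C=C(\C)CC/C=C(\C)CO | intermediate
4 | (2E,6E,10E)-12-[(tert-butyldimethylsilyl)oxy]-2,6,10-trimethyldodeca-2,6,10-trienal | CC(C)(C)[Si](C)(C)OC/C=C(\C)CC/C=C(\C)CC/C=C(\C)C=O | intermediate
5 | allenylboronic acid pinacol ester | C=C=CB1OC(C)(C)C(C)(C)O1 | starting material
6 | O-pinacolboryl ester of 7 (borate of the 4R carbinol) | CC(C)(C)[Si](C)(C)OC/C=C(\C)CC/C=C(\C)CC/C=C(\C)[C@H](OB1OC(C)(C)C(C)(C)O1)CC#C | intermediate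
7 | (4R,5E,9E,13E)-15-[(tert-butyldimethylsilyl)oxy]-5,9,13-trimethylpentadeca-5,9,13-trien-1-yn-4-ol | CC(C)(C)[Si](C)(C)OC/C=C(\C)CC/C=C(\C)CC/C=C(\C)[C@H](O)CC#C | intermediate
8 | (4R,5E,9E,13E)-4,15-bis[(tert-butyldimethylsilyl)oxy]-5,9,13-trimethylpentadeca-5,9,13-trien-1-yne | CC(C)(C)[Si](C)(C)OC/C=C(\C)CC/C=C(\C)CC/C=C(\C)[C@H](O[Si](C)(C)C(C)(C)C)CC#C | intermediate
9 | lithium acetylide of 8 | CC(C)(C)[Si](C)(C)OC/C=C(\C)CC/C=C(\C)CC/C=C(\C)[C@H](O[Si](C)(C)C(C)(C)C)CC#C[Li] | intermediate
10 | methyl (5R,6E,10E,14E)-5,16-bis[(tert-butyldimethylsilyl)oxy]-6,10,14-trimethylhexadeca-6,10,14-trien-2-ynoate | CC(C)(C)[Si](C)(C)OC/C=C(\C)CC/C=C(\C)CC/C=C(\C)[C@H](O[Si](C)(C)C(C)(C)C)CC#CC(=O)OC | intermediate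
11 | 2-(iodomethyl)-4,4,5,5-tetramethyl-1,3,2-dioxaborolane | ICB1OC(C)(C)C(C)(C)O1 | starting material
12 | α-(diisobutylaluminio) enoate from 10 (Al trans to the C4 chain, 5R) | CC(C)(C)[Si](C)(C)OC/C=C(\C)CC/C=C(\C)CC/C=C(\C)[C@H](O[Si](C)(C)C(C)(C)C)C/C=C(/[Al](CC(C)C)CC(C)C)C(=O)OC | intermediate
13 | methyl (2Z,5R,6E,10E,14E)-5,16-bis[(tert-butyldimethylsilyl)oxy]-6,10,14-trimethyl-2-[(4,4,5,5-tetramethyl-1,3,2-dioxaborolan-2-yl)methyl]hexadeca-2,6,10,14-tetraenoate | CC(C)(C)[Si](C)(C)OC/C=C(\C)CC/C=C(\C)CC/C=C(\C)[C@H](O[Si](C)(C)C(C)(C)C)C/C=C(/CB1OC(C)(C)C(C)(C)O1)C(=O)OC | intermediate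
14 | methyl (2Z,5R,6E,10E,14E)-5-[(tert-butyldimethylsilyl)oxy]-16-hydroxy-6,10,14-trimethyl-2-[(4,4,5,5-tetramethyl-1,3,2-dioxaborolan-2-yl)methyl]hexadeca-2,6,10,14-tetraenoate | OC/C=C(\C)CC/C=C(\C)CC/C=C(\C)[C@H](O[Si](C)(C)C(C)(C)C)C/C=C(/CB1OC(C)(C)C(C)(C)O1)C(=O)OC | intermediate
15 | methyl (2Z,5R,6E,10E,14E)-5-[(tert-butyldimethylsilyl)oxy]-6,10,14-trimethyl-16-oxo-2-[(4,4,5,5-tetramethyl-1,3,2-dioxaborolan-2-yl)methyl]hexadeca-2,6,10,14-tetraenoate | O=C/C=C(\C)CC/C=C(\C)CC/C=C(\C)[C@H](O[Si](C)(C)C(C)(C)C)C/C=C(/CB1OC(C)(C)C(C)(C)O1)C(=O)OC | intermediate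
16 | macrocyclic (1R,2S,13R) methyl ester with C2–O–Bpin (14-membered carbocycle closed, lactone not yet formed) | COC(=O)C(=C)[C@H]1C[C@@H](O[Si](C)(C)C(C)(C)C)/C(C)=C/CC/C(C)=C/CC/C(C)=C/[C@@H]1OB2OC(C)(C)C(C)(C)O2 | intermediate
17 | (1R,2S,3E,7E,11E,13R)-13-[(tert-butyldimethylsilyl)oxy]cembra-3,7,11,15(17)-tetraen-16,2-olide | C=C1C(=O)O[C@H]2/C=C(\C)CC/C=C(\C)CC/C=C(\C)[C@H](O[Si](C)(C)C(C)(C)C)C[C@H]12 | intermediate
18 | (1R,2S,3E,7E,11E,13R)-13-hydroxycembra-3,7,11,15(17)-tetraen-16,2-olide | C=C1C(=O)O[C@H]2/C=C(\C)CC/C=C(\C)CC/C=C(\C)[C@H](O)C[C@H]12 | intermediate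
19 | (1R,2S,3E,7E,11R,12R,13R)-11,12-epoxy-13-hydroxycembra-3,7,15(17)-trien-16,2-olide (erythro epoxy alcohol) | C=C1C(=O)O[C@H]2/C=C(\C)CC/C=C(\C)CC[C@H]3O[C@]3(C)[C@H](O)C[C@H]12 | intermediate
20 | (1R,2S,3E,7E,11R,12S,13S)-13-acetoxy-11,12-epoxycembra-3,7,15(17)-trien-16,2-olide | C=C1C(=O)O[C@H]2/C=C(\C)CC/C=C(\C)CC[C@H]3O[C@]3(C)[C@@H](OC(C)=O)C[C@H]12 | target

**Totals**
Total step count: 13. Longest linear sequence: 13 steps (1 → 20; 5 and 11 are purchased).

**Three steps most likely to fail**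

Step 7 (hydroalumination and borylmethylation): the aluminium intermediate may alkylate sluggishly or lose olefin geometry. The fallback sets out from 10 and comes back at 13. Pd(PPh3)4-catalysed cis-hydrostannation of 10 with Bu3SnH (THF, 0 °C) gives the α-stannyl enoate methyl (2E,5R,6E,10E,14E)-5,16-bis[(tert-butyldimethylsilyl)oxy]-6,10,14-trimethyl-2-(tributylstannyl)hexadeca-2,6,10,14-tetraenoate F1. Iododestannylation (I2, CH2Cl2, 0 °C) with retention gives the α-iodo enoate methyl (2E,5R,6E,10E,14E)-5,16-bis[(tert-butyldimethylsilyl)oxy]-2-iodo-6,10,14-trimethylhexadeca-2,6,10,14-tetraenoate F2. Negishi coupling of F2 with (pinacolboryl)methylzinc iodide (from 11 and Zn dust, THF) under PdCl2(dppf) catalysis gives 13 with the same olefin geometry.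

Step 10 (the proposed new macrocyclisation): the catalyst may not override the tether in choosing the aldehyde face, or oligomerisation may compete. The fallback uses known auxiliary-controlled allylboration in place of catalyst control; it sets out from 10 and comes back at 17. Ester exchange of 11 with the camphor-derived diol (whichever enantiomer leads to the 1R,2S lactone) gives the chiral reagent 2-exo,3-exo-dihydroxy-3-endo-phenylbornane iodomethylboronate F3. Step 7 conditions applied to 10 with F3 in place of 11 give the camphordiol boronate analogue of 13 F4. PPTS in MeOH gives the camphordiol boronate analogue of 14 F5, and MnO2 gives the camphordiol boronate analogue of 15 F6. Intramolecular allylboration of F6 at 1 mM (Sc(OTf)3 10 mol%, CH2Cl2, −40 °C, or simply toluene at 80 °C) is stereospecific for the anti adduct and face-selective through the boron-bound auxiliary. TsOH-promoted lactonisation then gives 17, and any minor C1/C2 diastereomer is removed by chromatography.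

Step 13 (Mitsunobu inversion at a hindered carbinol next to the epoxide, with an α-methylene lactone present): the fallback sets out from 19 and comes back at 20. Sulfonylation with ClCH2SO2Cl and pyridine (CH2Cl2, 0 °C) gives the (1R,2S,3E,7E,11R,12S,13R)-13-[(chloromethanesulfonyl)oxy]-11,12-epoxycembra-3,7,15(17)-trien-16,2-olide F7. SN2 displacement with CsOAc and 18-crown-6 (toluene, 80 °C) inverts C13 and gives 20 without any phosphine.

**Further compounds**
F1 | step 7 | methyl (2E,5R,6E,10E,14E)-5,16-bis[(tert-butyldimethylsilyl)oxy]-6,10,14-trimethyl-2-(tributylstannyl)hexadeca-2,6,10,14-tetraenoate | CC(C)(C)[Si](C)(C)OC/C=C(\C)CC/C=C(\C)CC/C=C(\C)[C@H](O[Si](C)(C)C(C)(C)C)C/C=C(/[Sn](CCCC)(CCCC)CCCC)C(=O)OC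
F2 | step 7 | methyl (2E,5R,6E,10E,14E)-5,16-bis[(tert-butyldimethylsilyl)oxy]-2-iodo-6,10,14-trimethylhexadeca-2,6,10,14-tetraenoate | CC(C)(C)[Si](C)(C)OC/C=C(\C)CC/C=C(\C)CC/C=C(\C)[C@H](O[Si](C)(C)C(C)(C)C)C/C=C(/I)C(=O)OC
F3 | step 10 | camphor-derived 2-exo,3-exo-dihydroxy-3-endo-phenylbornane iodomethylboronate (one enantiomer; the diol unit is drawn without stereodescriptors throughout F3–F6) | ICB1OC2C3(C)CCC(C3(C)C)C2(c4ccccc4)O1
F4 | step 10 | camphordiol boronate analogue of 13 | CC(C)(C)[Si](C)(C)OC/C=C(\C)CC/C=C(\C)CC/C=C(\C)[C@H](O[Si](C)(C)C(C)(C)C)C/C=C(/CB1OC2C3(C)CCC(C3(C)C)C2(c4ccccc4)O1)C(=O)OC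
F5 | step 10 | camphordiol boronate analogue of 14 | OC/C=C(\C)CC/C=C(\C)CC/C=C(\C)[C@H](O[Si](C)(C)C(C)(C)C)C/C=C(/CB1OC2C3(C)CCC(C3(C)C)C2(c4ccccc4)O1)C(=O)OC
F6 | step 10 | camphordiol boronate analogue of 15 | O=C/C=C(\C)CC/C=C(\C)CC/C=C(\C)[C@H](O[Si](C)(C)C(C)(C)C)C/C=C(/CB1OC2C3(C)CCC(C3(C)C)C2(c4ccccc4)O1)C(=O)OC
F7 | step 13 | (1R,2S,3E,7E,11R,12S,13R)-13-[(chloromethanesulfonyl)oxy]-11,12-epoxycembra-3,7,15(17)-trien-16,2-olide | C=C1C(=O)O[C@H]2/C=C(\C)CC/C=C(\C)CC[C@H]3O[C@]3(C)[C@H](OS(=O)(=O)CCl)C[C@H]12
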